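**Strategy**

Everything rests on the bond between C2 of the dihydropyranone ring (ring C) and C6 of the 2,2-dimethylchroman unit. C2, the only stereocentre, lies β to the C4 ketone, so the flavanone is the 1,4-adduct of an aryl nucleophile and a flat chromone. A rhodium/chiral-diene-catalysed asymmetric conjugate addition of (2,2-dimethylchroman-6-yl)boronic acid to 7-(methoxymethoxy)-8-prenylchromone joins the two halves, turns sp2 C2 into the (S)-configured centre and sets the final oxidation level in one operation. The chromone precursor carries its C8 prenyl group from an aromatic Claisen rearrangement; the boronic acid comes from 4-bromophenol and isoprene. Acidic removal of the MOM group ends the route.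

Key step: step 7

Assumption on starting materials: compounds 1, 2, 8 and 9 are taken as purchased.

Assumption on the sense of induction: the (R,R)-diene ligand is taken to give (R)-3-arylcyclohexanones, which corresponds by the same facial approach to the (2R)-flavanone. The (S,S)-ligand is therefore specified for the (2S) product. Should the sense be opposite on this chromone, the antipodal ligand is used with no other change.

**Route**

Step 1
Reactants: 1 7-hydroxy-4H-chromen-4-one (7-hydroxychromone); 2 3-chloro-3-methylbut-1-yne
Product: 3 7-[(2-methylbut-3-yn-2-yl)oxy]-4H-chromen-4-one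
Conditions: K2CO3, KI (cat.), CuI (cat.), acetone, reflux
Reagents that add atoms: none
Why: Copper-assisted Williamson-type O-alkylation of the only phenol by the tertiary propargylic chloride is the standard entry to aryl 1,1-dimethylpropargyl ethers and should work on the acidic 7-OH as it does on 7-hydroxycoumarins.

Step 2
Reactants: 3 7-[(2-methylbut-3-yn-2-yl)oxy]-4H-chromen-4-one
Product: 4 7-[(2-methylbut-3-en-2-yl)oxy]-4H-chromen-4-one
Conditions: H2 (1 atm), Lindlar catalyst (Pd/CaCO3, Pb-poisoned), quinoline, EtOAc, rt
Reagents that add atoms: none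
Why: Lindlar semihydrogenation should stop at the terminal alkene and leave the chromone C2=C3 bond, a vinylogous ester, untouched.

Step 3
Reactants: 4 7-[(2-methylbut-3-en-2-yl)oxy]-4H-chromen-4-one
Product: 6 7-hydroxy-8-(3-methylbut-2-en-1-yl)-4H-chromen-4-one, via ortho-dienone 5 (not isolated)
Conditions: N,N-diethylaniline, 150 °C, Ar
Reagents that add atoms: none
Why: The aromatic Claisen ([3,3]-sigmatropic) rearrangement of the 1,1-dimethylallyl ether should deliver a linear prenyl group to C8 rather than C6, because conjugation of O1 with the C4 carbonyl gives the C7–C8 bond the higher double-bond character, and the dienone then tautomerises to the phenol.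

Step 4
Reactants: 6 7-hydroxy-8-(3-methylbut-2-en-1-yl)-4H-chromen-4-one
Product: 7 7-(methoxymethoxy)-8-(3-methylbut-2-en-1-yl)-4H-chromen-4-one
Conditions: MOMCl, K2CO3, acetone, 0 °C to rt
Reagents that add atoms: chloromethyl methyl ether (MOMCl), COCCl
Why: Phenol O-alkylation to the MOM acetal gives a group that is stable to the aqueous base of step 7 and prevents formation of a 7-phenoxide that would deactivate the chromone as a Michael acceptor.

Step 5
Reactants: 8 4-bromophenol; 9 isoprene (2-methylbuta-1,3-diene)
Product: 11 6-bromo-2,2-dimethyl-3,4-dihydro-2H-chromene, via 4-bromo-2-prenylphenol 10 (not isolated)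
Conditions: Amberlyst 15 (cat.), THF/heptane, 65 °C
Reagents that add atoms: none
Why: Acid-catalysed Friedel–Crafts prenylation ortho to the OH (para position blocked by Br) followed by Markovnikov intramolecular hydroalkoxylation of the prenyl olefin through the tertiary cation should close the 2,2-dimethylchroman ring.

Step 6
Reactants: 11 6-bromo-2,2-dimethyl-3,4-dihydro-2H-chromene
Product: 14 (2,2-dimethyl-3,4-dihydro-2H-chromen-6-yl)boronic acid, via aryllithium 12 (not isolated), via lithium aryltriisopropoxyborate 13 (not isolated)
Conditions: n-BuLi, THF, −78 °C; B(Oi-Pr)3, −78 °C to rt; 1 M aq HCl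
Reagents that add atoms: triisopropyl borate, CC(C)OB(OC(C)C)OC(C)C; water, O
Why: Bromine–lithium exchange, trapping of the aryllithium with the trialkyl borate and acidic hydrolysis is the standard arylboronic acid synthesis, and the chroman ether is inert to n-BuLi at −78 °C.

Step 7
Reactants: 7 7-(methoxymethoxy)-8-(3-methylbut-2-en-1-yl)-4H-chromen-4-one; 14 (2,2-dimethyl-3,4-dihydro-2H-chromen-6-yl)boronic acid (2.5 equiv)
Product: 15 (2S)-2-(2,2-dimethyl-3,4-dihydro-2H-chromen-6-yl)-7-(methoxymethoxy)-8-(3-methylbut-2-en-1-yl)-2,3-dihydro-4H-chromen-4-one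
Conditions: [RhCl(C2H4)2]2 (2.5 mol %), (1S,4S)-2,5-diphenylbicyclo[2.2.2]octa-2,5-diene [(S,S)-Ph-bod*] (5.5 mol %), aq KOH (0.2 equiv), 1,4-dioxane/H2O (10:1), 40 °C
Reagents that add atoms: none
Why: Transmetalation of 14 to the hydroxo-rhodium(I)–diene complex gives an aryl–Rh(I) species, the C2=C3 bond of 7 coordinates, and enantio-determining migratory insertion places the aryl group on C2 to give a rhodium oxa-π-allyl (enolate) over C3–C4–O that water protonates, releasing 15 and regenerating Rh–OH. The closest known reaction type is the Hayashi–Miyaura rhodium-catalysed asymmetric 1,4-addition of arylboronic acids to enones, which is established for chromones as a route to flavanones. No ring is closed; the step is an intermolecular C(sp2)–C(sp3) bond formation between the two fragments. The single new stereocentre, C2, is controlled by the C2-symmetric chiral diene on rhodium, which should direct the aryl group to the Re face of C2 of the flat chromone and so give the (2S) configuration. The step needs enantioface selectivity, 1,4- over 1,2-selectivity and chemoselectivity against the prenyl olefin: the first comes from the ligand, the second from the much higher reactivity of the enone than of the product ketone at 40 °C, and the third from the inertness of an unactivated trisubstituted alkene to aryl–rhodium insertion. The MOM group keeps O7 from forming a phenoxide that would deactivate the enone, and the small charge of KOH, buffered by the excess boronic acid, should prevent retro-oxa-Michael opening of 15 and with it racemisation.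

Step 8
Reactants: 15 (2S)-2-(2,2-dimethyl-3,4-dihydro-2H-chromen-6-yl)-7-(methoxymethoxy)-8-(3-methylbut-2-en-1-yl)-2,3-dihydro-4H-chromen-4-one
Product: 16 euchrenone a17, (2S)-2-(2,2-dimethyl-3,4-dihydro-2H-chromen-6-yl)-7-hydroxy-8-(3-methylbut-2-en-1-yl)-2,3-dihydro-4H-chromen-4-one
Conditions: HCl (cat., methanolic), MeOH, rt to 40 °C
Reagents that add atoms: none
Why: Acid-catalysed acetal exchange of the aryl MOM ether with methanol should free the phenol under conditions that do not open the flavanone ring (no base, so C2 keeps its configuration) and are too mild to cyclise the prenyl chain onto the new 7-OH.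

**Compound list**

1 | 7-hydroxy-4H-chromen-4-one (7-hydroxychromone) | O=c1ccoc2cc(O)ccc12 | starting material
2 | 3-chloro-3-methylbut-1-yne | C#CC(C)(C)Cl | starting material
3 | 7-[(2-methylbut-3-yn-2-yl)oxy]-4H-chromen-4-one | C#CC(C)(C)Oc1ccc2c(c1)occc2=O | intermediate
4 | 7-[(2-methylbut-3-en-2-yl)oxy]-4H-chromen-4-one | C=CC(C)(C)Oc1ccc2c(c1)occc2=O | intermediate
5 | 8-(3-methylbut-2-en-1-yl)-8H-chromene-4,7-dione (ortho-dienone, racemic, transient) | CC(C)=CCC1C(=O)C=CC2=C1OC=CC2=O | intermediate (not isolated)
6 | 7-hydroxy-8-(3-methylbut-2-en-1-yl)-4H-chromen-4-one | CC(C)=CCc1c(O)ccc2c1occc2=O | intermediate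
7 | 7-(methoxymethoxy)-8-(3-methylbut-2-en-1-yl)-4H-chromen-4-one | COCOc1ccc2c(c1CC=C(C)C)occc2=O | intermediate
8 | 4-bromophenol | Oc1ccc(Br)cc1 | starting material
9 | isoprene (2-methylbuta-1,3-diene) | C=CC(C)=C | starting material
10 | 4-bromo-2-(3-methylbut-2-en-1-yl)phenol | CC(C)=CCc1cc(Br)ccc1O | intermediate (not isolated)
11 | 6-bromo-2,2-dimethyl-3,4-dihydro-2H-chromene | CC1(C)CCc2cc(Br)ccc2O1 | intermediate
12 | (2,2-dimethyl-3,4-dihydro-2H-chromen-6-yl)lithium | [Li]c1ccc2OC(C)(C)CCc2c1 | intermediate (not isolated)
13 | lithium (2,2-dimethyl-3,4-dihydro-2H-chromen-6-yl)tri(propan-2-yloxy)borate | [Li+].CC(C)O[B-](OC(C)C)(OC(C)C)c1ccc2OC(C)(C)CCc2c1 | intermediate (not isolated)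
14 | (2,2-dimethyl-3,4-dihydro-2H-chromen-6-yl)boronic acid | OB(O)c1ccc2OC(C)(C)CCc2c1 | intermediate
15 | (2S)-2-(2,2-dimethyl-3,4-dihydro-2H-chromen-6-yl)-7-(methoxymethoxy)-8-(3-methylbut-2-en-1-yl)-2,3-dihydro-4H-chromen-4-one | CC(C)=CCc1c(OCOC)ccc2c1O[C@H](c1ccc3c(c1)CCC(C)(C)O3)CC2=O | intermediate
16 | euchrenone a17, (2S)-2-(2,2-dimethyl-3,4-dihydro-2H-chromen-6-yl)-7-hydroxy-8-(3-methylbut-2-en-1-yl)-2,3-dihydro-4H-chromen-4-one | CC(C)=CCc1c(O)ccc2c1O[C@H](c1ccc3c(c1)CCC(C)(C)O3)CC2=O | target

**Summary**

Total step count: 8.
Longest linear sequence: 6 steps (steps 1, 2, 3, 4, 7, 8); the boronic acid branch is 2 steps (5, 6).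

**Steps most likely to fail, with fallbacks**

1. Step 7. The risks are insufficient facial selectivity, slow insertion into the 7-alkoxy-deactivated chromone with competing protodeboronation of the electron-rich boronic acid, and base-induced ring opening that erodes the enantiomeric purity. The fallback separates bond formation from stereocontrol. It sets out from 7 and 14: an achiral cationic palladium(II) catalyst (Pd(TFA)2, 2,2'-bipyridine, aqueous medium, 60 °C) should effect the same conjugate addition and give the racemic MOM-protected flavanone F1. A kinetic resolution by asymmetric transfer hydrogenation follows (Noyori–Ikariya Ru–TsDPEN catalyst of the configuration that reduces the (2R)-ketone faster, HCO2H/Et3N, rt). It should convert the (2R)-enantiomer into the cis-(2R,4R)-flavan-4-ol F2 and leave the (2S)-ketone, which is separated by chromatography. The fallback comes back to the route at 15.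

2. Step 3. The risks are migration to C6 in place of C8 and loss of the tertiary allyl group by elimination at the temperature of the rearrangement. The fallback moves the rearrangement to an acetophenone in which the hydrogen-bonded 2-OH fixes the regiochemistry. It sets out from 2 and purchased 2,4-dihydroxyacetophenone F3. Alkylation of the free 4-OH with 2 (K2CO3, KI, CuI, acetone) should give the propargyl ether F4, and Lindlar semihydrogenation the 1,1-dimethylallyl ether F5. Claisen rearrangement (N,N-diethylaniline, heat) should give 2,4-dihydroxy-3-prenylacetophenone F6, and MOMCl/K2CO3 should protect the non-chelated 4-OH to give F7. Condensation with N,N-dimethylformamide dimethyl acetal should give the enaminone F8, and mild acid (PPTS or silica gel, CH2Cl2) should close the pyranone ring with loss of dimethylamine. The fallback comes back to the route at 7.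

3. Step 8. The risks are acid-promoted cyclisation of the prenyl chain onto the freed 7-OH and addition of HCl or methanol across the olefin before acetal cleavage is complete. The fallback changes the protecting-group strategy to one cleaved by fluoride. It sets out from 6: silylation (TIPSCl, imidazole, DMF) should give the silyl ether F9. Conjugate addition of 14 as in step 7, with the preformed hydroxo-rhodium–diene complex and no added KOH, should give the (2S)-silyl-protected flavanone F10. Buffered desilylation (TBAF/AcOH, THF, 0 °C) should then free the phenol without acid and without free phenoxide. The fallback comes back to the route at 16.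

**Further compounds**

F1 | step 7 | racemic 2-(2,2-dimethyl-3,4-dihydro-2H-chromen-6-yl)-7-(methoxymethoxy)-8-(3-methylbut-2-en-1-yl)-2,3-dihydro-4H-chromen-4-one | CC(C)=CCc1c(OCOC)ccc2c1OC(c1ccc3c(c1)CCC(C)(C)O3)CC2=O
F2 | step 7 | (2R,4R)-2-(2,2-dimethyl-3,4-dihydro-2H-chromen-6-yl)-7-(methoxymethoxy)-8-(3-methylbut-2-en-1-yl)-3,4-dihydro-2H-chromen-4-ol (cis) | CC(C)=CCc1c(OCOC)ccc2c1O[C@@H](c1ccc3c(c1)CCC(C)(C)O3)C[C@H]2O
F3 | step 3 | 1-(2,4-dihydroxyphenyl)ethan-1-one (2,4-dihydroxyacetophenone, purchased) | CC(=O)c1ccc(O)cc1O
F4 | step 3 | 1-{2-hydroxy-4-[(2-methylbut-3-yn-2-yl)oxy]phenyl}ethan-1-one | CC(=O)c1ccc(OC(C)(C)C#C)cc1O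
F5 | step 3 | 1-{2-hydroxy-4-[(2-methylbut-3-en-2-yl)oxy]phenyl}ethan-1-one | CC(=O)c1ccc(OC(C)(C)C=C)cc1O
F6 | step 3 | 1-[2,4-dihydroxy-3-(3-methylbut-2-en-1-yl)phenyl]ethan-1-one | CC(=O)c1ccc(O)c(CC=C(C)C)c1O
F7 | step 3 | 1-[2-hydroxy-4-(methoxymethoxy)-3-(3-methylbut-2-en-1-yl)phenyl]ethan-1-one | CC(=O)c1ccc(OCOC)c(CC=C(C)C)c1O
F8 | step 3 | (E)-3-(dimethylamino)-1-[2-hydroxy-4-(methoxymethoxy)-3-(3-methylbut-2-en-1-yl)phenyl]prop-2-en-1-one | CN(C)/C=C/C(=O)c1ccc(OCOC)c(CC=C(C)C)c1O
F9 | step 8 | 8-(3-methylbut-2-en-1-yl)-7-{[tri(propan-2-yl)silyl]oxy}-4H-chromen-4-one | CC(C)=CCc1c(O[Si](C(C)C)(C(C)C)C(C)C)ccc2c1occc2=O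
F10 | step 8 | (2S)-2-(2,2-dimethyl-3,4-dihydro-2H-chromen-6-yl)-8-(3-methylbut-2-en-1-yl)-7-{[tri(propan-2-yl)silyl]oxy}-2,3-dihydro-4H-chromen-4-one | CC(C)=CCc1c(O[Si](C(C)C)(C(C)C)C(C)C)ccc2c1O[C@H](c1ccc3c(c1)CCC(C)(C)O3)CC2=O
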